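**Retrosynthetic overview**
- The sulfate is installed last on a triol aldehyde whose catechol pair is masked as a cyclic carbonate; the aldehyde comes from ortho-lithiation between two OMOM groups, and the C9 methyl from a C9 carboxyl group.
- The strategy rests on ring B (C5–C10): quaternary C9 (CH3, CH2Ar) is bonded to the ring-fusion C10–H, which is allylic to C5=C6. With the C9 methyl read as CO2H, O=C–C9–C10–C5=C6 is a γ,δ-unsaturated acid, the retron of an Ireland–Claisen rearrangement whose C6–O bond lies in a δ-lactone.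
- Disconnections: C9–C10 ([3,3] ring contraction), C9–C11 (lactone enolate benzylation), C5–C6 (acylation of a cyclohexenylzinc), lactone C–O.
- Ring order: ring A and the arene are bought; a temporary δ-lactone ring is closed on the C6–C9 chain; ring B is formed from it in the key step.

Key step: step 12

Remark (assumption): the target is taken as the free aryl hydrogen sulfate as drawn; it is liberated last from its pyridinium salt and handled cold. Decalin carbons carry drimane-type numbers (ring A = C1–C5, C10; ring B = C5–C10; C11 = benzylic CH2).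

**Route**

Step 1
Reactants: 1 2,2-dimethylcyclohexanone
Product: 2 (2,2-dimethylcyclohexylidene)hydrazine
Conditions: N2H4·H2O (5 equiv), Et3N, EtOH, reflux
Reagents that add atoms: hydrazine (as hydrate), NN
Why: Hydrazone condensation of an unhindered-side ketone; excess hydrazine should suppress azine formation.

Step 2
Reactants: 2 (2,2-dimethylcyclohexylidene)hydrazine
Product: 3 1-iodo-6,6-dimethylcyclohex-1-ene
Conditions: I2 (2.2 equiv), 1,1,3,3-tetramethylguanidine, Et2O, 0 °C to rt; brief warming to 90 °C to eliminate any gem-diiodide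
Reagents that add atoms: iodine, II
Why: Barton vinyl iodide synthesis; with C2 quaternary, elimination can only go toward the single α-CH2, so one regioisomer should form.

Step 3
Reactants: 4 (R)-5-methoxy-3-methyl-5-oxopentanoic acid [(R)-methyl hydrogen 3-methylglutarate]
Product: 5 methyl (S)-5-chloro-3-methyl-5-oxopentanoate (same spatial arrangement as 4; the descriptor changes by priority only)
Conditions: (COCl)2, DMF (cat.), CH2Cl2, 0 °C to rt
Reagents that add atoms: oxalyl chloride, O=C(Cl)C(=O)Cl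
Why: Vilsmeier-catalysed acid chloride formation; the stereocentre is β to both carbonyls and cannot epimerise.

Step 4
Reactants: 3 1-iodo-6,6-dimethylcyclohex-1-ene; 5 methyl (S)-5-chloro-3-methyl-5-oxopentanoate
Product: 8 methyl (R)-5-(6,6-dimethylcyclohex-1-en-1-yl)-3-methyl-5-oxopentanoate, via vinyllithium 6 (not isolated), via vinylzinc chloride 7 (not isolated)
Conditions: t-BuLi (2 equiv), THF, −78 °C; ZnCl2, −78 to 0 °C; then 5, Pd(PPh3)4 (5 mol %, zerovalent palladium), 0 °C to rt
Reagents that add atoms: none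
Why: Iodine–lithium exchange, transmetalation to zinc and Negishi acylation form the C5–C6 bond; the organozinc should tolerate the methyl ester and react only at the acid chloride.

Step 5
Reactants: 8 methyl (R)-5-(6,6-dimethylcyclohex-1-en-1-yl)-3-methyl-5-oxopentanoate
Product: 9 methyl (3R,5R)-5-(6,6-dimethylcyclohex-1-en-1-yl)-5-hydroxy-3-methylpentanoate
Conditions: (S)-2-methyl-CBS-oxazaborolidine (0.2 equiv), catecholborane (1.5 equiv), toluene, −78 °C; MeOH quench, aq. carbonate wash
Reagents that add atoms: none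
Why: Corey–Bakshi–Shibata reduction with the α-branched cyclohexenyl group as the large substituent should give the (5R)-carbinol (C6) under reagent control, leaving the ester untouched.

Step 6
Reactants: 9 methyl (3R,5R)-5-(6,6-dimethylcyclohex-1-en-1-yl)-5-hydroxy-3-methylpentanoate
Product: 10 (4R,6R)-6-(6,6-dimethylcyclohex-1-en-1-yl)-4-methyloxan-2-one (cis δ-lactone)
Conditions: PPTS (0.1 equiv), toluene, 70 °C, 4 Å molecular sieves
Reagents that add atoms: none
Why: Acid-catalysed lactonisation (intramolecular transesterification) of a δ-hydroxy ester, mild enough not to ionise the allylic carbinol; the methyl and cyclohexenyl groups end up cis, both equatorial.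

Step 7
Reactants: 11 2,4,5-trihydroxybenzaldehyde
Product: 12 2,4,5-tris(methoxymethoxy)benzaldehyde
Conditions: MOMCl (4.5 equiv), i-Pr2NEt (6 equiv), CH2Cl2, 0 to 40 °C, argon
Reagents that add atoms: chloromethyl methyl ether, COCCl
Why: O-alkylation of the three phenols (MOM protection); excess reagent and warming should also cap the hydrogen-bonded ortho phenol.

Step 8
Reactants: 12 2,4,5-tris(methoxymethoxy)benzaldehyde
Product: 13 [2,4,5-tris(methoxymethoxy)phenyl]methanol
Conditions: NaBH4, MeOH–THF, 0 °C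
Reagents that add atoms: none
Why: Borohydride reduction of an aryl aldehyde; the MOM acetals are inert to hydride.

Step 9
Reactants: 13 [2,4,5-tris(methoxymethoxy)phenyl]methanol
Product: 14 1-(bromomethyl)-2,4,5-tris(methoxymethoxy)benzene
Conditions: CBr4, PPh3, CH2Cl2, −20 to 0 °C; rapid filtration and immediate use
Reagents that add atoms: carbon tetrabromide, BrC(Br)(Br)Br
Why: Appel bromination under neutral conditions spares the acid-labile MOM groups; the electron-rich bromide is not stored.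

Step 10
Reactants: 10 (4R,6R)-6-(6,6-dimethylcyclohex-1-en-1-yl)-4-methyloxan-2-one; 14 1-(bromomethyl)-2,4,5-tris(methoxymethoxy)benzene
Product: 16 (3S,4R,6R)-6-(6,6-dimethylcyclohex-1-en-1-yl)-4-methyl-3-[2,4,5-tris(methoxymethoxy)benzyl]oxan-2-one, via lactone lithium enolate 15 (not isolated)
Conditions: LiN(i-Pr)2 (1.05 equiv), THF, −78 °C; then 14, DMPU, −78 to −40 °C
Reagents that add atoms: none
Why: Lactone enolate alkylation (SN2) with a reactive benzylic bromide forms C9–C11, mainly trans to the neighbouring methyl; either C3 epimer serves, because this centre becomes sp2 in the next step.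

Step 11
Reactants: 16 (3S,4R,6R)-6-(6,6-dimethylcyclohex-1-en-1-yl)-4-methyl-3-[2,4,5-tris(methoxymethoxy)benzyl]oxan-2-one
Product: 18 (2R,4R)-6-(tert-butyldimethylsilyloxy)-2-(6,6-dimethylcyclohex-1-en-1-yl)-4-methyl-5-[2,4,5-tris(methoxymethoxy)benzyl]-3,4-dihydro-2H-pyran (cyclic silyl ketene acetal), via benzyl lactone lithium enolate 17 (not isolated)
Conditions: LiN(i-Pr)2 (1.2 equiv), THF, −78 °C; TBSCl, DMPU, −78 °C to rt; pentane, filtration, no aqueous acid
Reagents that add atoms: tert-butyldimethylsilyl chloride, CC(C)(C)[Si](C)(C)Cl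
Why: Enolisation and O-silylation in a polar medium give the ketene acetal, whose double-bond geometry is fixed by the ring.

Step 12
Reactants: 18 (2R,4R)-6-(tert-butyldimethylsilyloxy)-2-(6,6-dimethylcyclohex-1-en-1-yl)-4-methyl-5-[2,4,5-tris(methoxymethoxy)benzyl]-3,4-dihydro-2H-pyran
Product: 20 (1S,2R,8aR)-2,5,5-trimethyl-1-[2,4,5-tris(methoxymethoxy)benzyl]-1,2,3,5,6,7,8,8a-octahydronaphthalene-1-carboxylic acid, via tert-butyldimethylsilyl ester 19 (not isolated)
Conditions: toluene (1% Et3N), sealed tube, 110–140 °C; then AcOH–THF–H2O, rt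
Reagents that add atoms: none
Why: Heating should trigger a concerted suprafacial [3,3] shift over C9=C(OSi)–O–C6–C5=C10, in which the C9–C10 bond forms as the C6–O bond breaks and the alkene moves to C5=C6; this is an Ireland–Claisen rearrangement run as the known ring contraction of 6-alkenyl δ-lactone silyl ketene acetals to cyclohexenecarboxylic acids, with the thermal 2-alkenyl-dihydropyran to cyclohexenecarbaldehyde rearrangement as a close relative. Ring B is closed pericyclically by contraction of the six-membered lactone onto carbon; because the C7–C8 tether joins positions 1 and 4 of the array, only a bridged boat resembling 2-oxabicyclo[2.2.2]octene is open, and the new six-membered ring carries a cis C5=C6 bond. C9 is set because C10 can reach only the ketene acetal face on which the C6 cyclohexenyl group sits, and C10 is set because the ring A alkene is locked with H10 inside the boat and C1 outside, which puts the carboxyl carbon anti to H10 and the benzyl group syn to it; the C6 carbinol centre is transferred to both and is itself lost. The step needs one face at each terminus, and this is secured by the single C6 configuration, the ring-locked geometry of both alkenes and the cis relation of the C8 methyl to the C6 substituent, which places Me8 trans to the carboxyl. Crowding of the siloxy group against the C4 gem-dimethyl carbon is the expected cost and is met by temperature; the labile silyl ester is cleaved at silicon by aqueous acetic acid, which leaves the MOM ethers intact.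

Step 13
Reactants: 20 (1S,2R,8aR)-2,5,5-trimethyl-1-[2,4,5-tris(methoxymethoxy)benzyl]-1,2,3,5,6,7,8,8a-octahydronaphthalene-1-carboxylic acid
Product: 21 {(1S,2R,8aR)-2,5,5-trimethyl-1-[2,4,5-tris(methoxymethoxy)benzyl]-1,2,3,5,6,7,8,8a-octahydronaphthalen-1-yl}methanol
Conditions: LiAlH4, THF, 0 °C to reflux; Fieser work-up
Reagents that add atoms: none
Why: Hydride reduction of a hindered acid to the neopentyl alcohol; alkene and MOM ethers are inert.

Step 14
Reactants: 21 {(1S,2R,8aR)-2,5,5-trimethyl-1-[2,4,5-tris(methoxymethoxy)benzyl]-1,2,3,5,6,7,8,8a-octahydronaphthalen-1-yl}methanol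
Product: 22 (1S,2R,8aR)-2,5,5-trimethyl-1-[2,4,5-tris(methoxymethoxy)benzyl]-1,2,3,5,6,7,8,8a-octahydronaphthalene-1-carbaldehyde
Conditions: Dess–Martin periodinane, pyridine, CH2Cl2, 0 °C to rt
Reagents that add atoms: none
Why: Dess–Martin oxidation under buffered conditions; the aldehyde has no α-hydrogen and cannot epimerise.

Step 15
Reactants: 22 (1S,2R,8aR)-2,5,5-trimethyl-1-[2,4,5-tris(methoxymethoxy)benzyl]-1,2,3,5,6,7,8,8a-octahydronaphthalene-1-carbaldehyde
Product: 24 1-{[(1R,2R,8aS)-1,2,5,5-tetramethyl-1,2,3,5,6,7,8,8a-octahydronaphthalen-1-yl]methyl}-2,4,5-tris(methoxymethoxy)benzene, via aldehyde hydrazone 23 (not isolated)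
Conditions: N2H4·H2O, KOH, diethylene glycol, 130 °C then 200 °C
Reagents that add atoms: none
Why: Wolff–Kishner reduction (Huang-Minlon procedure) turns the neopentyl aldehyde into the C9 methyl; aryl MOM ethers and the isolated alkene tolerate hot base.

Step 16
Reactants: 24 1-{[(1R,2R,8aS)-1,2,5,5-tetramethyl-1,2,3,5,6,7,8,8a-octahydronaphthalen-1-yl]methyl}-2,4,5-tris(methoxymethoxy)benzene
Product: 26 2,3,6-tris(methoxymethoxy)-5-{[(1R,2R,8aS)-1,2,5,5-tetramethyl-1,2,3,5,6,7,8,8a-octahydronaphthalen-1-yl]methyl}benzaldehyde, via aryllithium 25 (not isolated)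
Conditions: n-BuLi, TMEDA, THF, −20 to 0 °C; DMF, −78 to 0 °C; H2O
Reagents that add atoms: N,N-dimethylformamide, CN(C)C=O
Why: Directed ortho-metalation occurs at the one ring CH flanked by two OMOM groups, and formylation of the aryllithium with DMF places CHO between them.

Step 17
Reactants: 26 2,3,6-tris(methoxymethoxy)-5-{[(1R,2R,8aS)-1,2,5,5-tetramethyl-1,2,3,5,6,7,8,8a-octahydronaphthalen-1-yl]methyl}benzaldehyde
Product: 27 2,3,6-trihydroxy-5-{[(1R,2R,8aS)-1,2,5,5-tetramethyl-1,2,3,5,6,7,8,8a-octahydronaphthalen-1-yl]methyl}benzaldehyde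
Conditions: HCl (about 1 M, from AcCl) in MeOH–THF, degassed, rt to 40 °C, argon
Reagents that add atoms: none
Why: Acid-catalysed transacetalisation removes the three aryl MOM groups; dilute protic acid in methanol should be too weak to protonate the trisubstituted C5=C6 alkene.

Step 18
Reactants: 27 2,3,6-trihydroxy-5-{[(1R,2R,8aS)-1,2,5,5-tetramethyl-1,2,3,5,6,7,8,8a-octahydronaphthalen-1-yl]methyl}benzaldehyde
Product: 28 5-hydroxy-2-oxo-6-{[(1R,2R,8aS)-1,2,5,5-tetramethyl-1,2,3,5,6,7,8,8a-octahydronaphthalen-1-yl]methyl}-1,3-benzodioxole-4-carbaldehyde (catechol cyclic carbonate)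
Conditions: 1,1'-carbonyldiimidazole (1.05 equiv), THF, 0 °C to rt, argon
Reagents that add atoms: 1,1'-carbonyldiimidazole, O=C(n1ccnc1)n1ccnc1
Why: Carbonylation of the catechol: only the vicinal pair can close a five-membered carbonate, and an acyl imidazole formed at the lone phenol can only transfer back, so the material should funnel to 28.

Step 19
Reactants: 28 5-hydroxy-2-oxo-6-{[(1R,2R,8aS)-1,2,5,5-tetramethyl-1,2,3,5,6,7,8,8a-octahydronaphthalen-1-yl]methyl}-1,3-benzodioxole-4-carbaldehyde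
Product: 30 pyridinium 2-formyl-3,4-dihydroxy-6-{[(1R,2R,8aS)-1,2,5,5-tetramethyl-1,2,3,5,6,7,8,8a-octahydronaphthalen-1-yl]methyl}phenyl sulfate, via carbonate sulfate pyridinium salt 29 (not isolated)
Conditions: SO3·pyridine (4 equiv), pyridine, rt; then H2O, rt; reversed-phase (C18) chromatography
Reagents that add atoms: sulfur trioxide–pyridine complex, [O-]S(=O)(=O)[n+]1ccccc1
Why: O-sulfation of the only free phenol, followed by hydrolysis of the labile aryl cyclic carbonate in aqueous pyridine, a medium in which the aryl sulfate monoester is stable.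

Step 20
Reactants: 30 pyridinium 2-formyl-3,4-dihydroxy-6-{[(1R,2R,8aS)-1,2,5,5-tetramethyl-1,2,3,5,6,7,8,8a-octahydronaphthalen-1-yl]methyl}phenyl sulfate
Product: 31 2-formyl-3,4-dihydroxy-6-{[(1R,2R,8aS)-1,2,5,5-tetramethyl-1,2,3,5,6,7,8,8a-octahydronaphthalen-1-yl]methyl}phenyl hydrogen sulfate (CNP0115595.2)
Conditions: Dowex 50WX8 (H+ form), H2O–MeOH, 0 °C; immediate freeze-drying
Reagents that add atoms: none
Why: Cation exchange on a sulfonic acid resin retains pyridinium and releases the acid form, which is kept cold to avoid autocatalytic hydrolysis.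

**Compound list**
1 | 2,2-dimethylcyclohexanone | CC1(C)CCCCC1=O | starting material
2 | (2,2-dimethylcyclohexylidene)hydrazine | NN=C1CCCCC1(C)C | intermediate
3 | 1-iodo-6,6-dimethylcyclohex-1-ene | IC1=CCCCC1(C)C | intermediate
4 | (R)-5-methoxy-3-methyl-5-oxopentanoic acid | COC(=O)C[C@H](C)CC(=O)O | starting material
5 | methyl (S)-5-chloro-3-methyl-5-oxopentanoate | COC(=O)C[C@H](C)CC(=O)Cl | intermediate
6 | (6,6-dimethylcyclohex-1-en-1-yl)lithium | [Li]C1=CCCCC1(C)C | intermediate
7 | (6,6-dimethylcyclohex-1-en-1-yl)zinc chloride | Cl[Zn]C1=CCCCC1(C)C | intermediate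
8 | methyl (R)-5-(6,6-dimethylcyclohex-1-en-1-yl)-3-methyl-5-oxopentanoate | COC(=O)C[C@H](C)CC(=O)C1=CCCCC1(C)C | intermediate
9 | methyl (3R,5R)-5-(6,6-dimethylcyclohex-1-en-1-yl)-5-hydroxy-3-methylpentanoate | COC(=O)C[C@H](C)C[C@@H](O)C1=CCCCC1(C)C | intermediate
10 | (4R,6R)-6-(6,6-dimethylcyclohex-1-en-1-yl)-4-methyloxan-2-one | O=C1C[C@H](C)C[C@H](C2=CCCCC2(C)C)O1 | intermediate
11 | 2,4,5-trihydroxybenzaldehyde | O=Cc1cc(O)c(O)cc1O | starting material
12 | 2,4,5-tris(methoxymethoxy)benzaldehyde | O=Cc1cc(OCOC)c(OCOC)cc1OCOC | intermediate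
13 | [2,4,5-tris(methoxymethoxy)phenyl]methanol | OCc1cc(OCOC)c(OCOC)cc1OCOC | intermediate
14 | 1-(bromomethyl)-2,4,5-tris(methoxymethoxy)benzene | BrCc1cc(OCOC)c(OCOC)cc1OCOC | intermediate
15 | lithium enolate of lactone 10 | [Li]OC1=C[C@H](C)C[C@H](C2=CCCCC2(C)C)O1 | intermediate
16 | (3S,4R,6R)-6-(6,6-dimethylcyclohex-1-en-1-yl)-4-methyl-3-[2,4,5-tris(methoxymethoxy)benzyl]oxan-2-one | O=C1[C@@H](Cc2cc(OCOC)c(OCOC)cc2OCOC)[C@H](C)C[C@H](C3=CCCCC3(C)C)O1 | intermediate
17 | lithium enolate of benzyl lactone 16 | [Li]OC1=C(Cc2cc(OCOC)c(OCOC)cc2OCOC)[C@H](C)C[C@H](C3=CCCCC3(C)C)O1 | intermediate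
18 | (2R,4R)-6-(tert-butyldimethylsilyloxy)-2-(6,6-dimethylcyclohex-1-en-1-yl)-4-methyl-5-[2,4,5-tris(methoxymethoxy)benzyl]-3,4-dihydro-2H-pyran | CC(C)(C)[Si](C)(C)OC1=C(Cc2cc(OCOC)c(OCOC)cc2OCOC)[C@H](C)C[C@H](C3=CCCCC3(C)C)O1 | intermediate
19 | tert-butyldimethylsilyl ester of acid 20 | C[C@@H]1CC=C2[C@@H](CCCC2(C)C)[C@]1(C(=O)O[Si](C)(C)C(C)(C)C)Cc1cc(OCOC)c(OCOC)cc1OCOC | intermediate
20 | (1S,2R,8aR)-2,5,5-trimethyl-1-[2,4,5-tris(methoxymethoxy)benzyl]-1,2,3,5,6,7,8,8a-octahydronaphthalene-1-carboxylic acid | C[C@@H]1CC=C2[C@@H](CCCC2(C)C)[C@]1(C(=O)O)Cc1cc(OCOC)c(OCOC)cc1OCOC | intermediate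
21 | {(1S,2R,8aR)-2,5,5-trimethyl-1-[2,4,5-tris(methoxymethoxy)benzyl]-1,2,3,5,6,7,8,8a-octahydronaphthalen-1-yl}methanol | C[C@@H]1CC=C2[C@@H](CCCC2(C)C)[C@]1(CO)Cc1cc(OCOC)c(OCOC)cc1OCOC | intermediate
22 | (1S,2R,8aR)-2,5,5-trimethyl-1-[2,4,5-tris(methoxymethoxy)benzyl]-1,2,3,5,6,7,8,8a-octahydronaphthalene-1-carbaldehyde | C[C@@H]1CC=C2[C@@H](CCCC2(C)C)[C@]1(C=O)Cc1cc(OCOC)c(OCOC)cc1OCOC | intermediate
23 | hydrazone of aldehyde 22 | C[C@@H]1CC=C2[C@@H](CCCC2(C)C)[C@]1(/C=N/N)Cc1cc(OCOC)c(OCOC)cc1OCOC | intermediate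
24 | 1-{[(1R,2R,8aS)-1,2,5,5-tetramethyl-1,2,3,5,6,7,8,8a-octahydronaphthalen-1-yl]methyl}-2,4,5-tris(methoxymethoxy)benzene | C[C@@H]1CC=C2[C@@H](CCCC2(C)C)[C@]1(C)Cc1cc(OCOC)c(OCOC)cc1OCOC | intermediate
25 | 3-lithio derivative of 24 (lithium between the two OMOM groups) | C[C@@H]1CC=C2[C@@H](CCCC2(C)C)[C@]1(C)Cc1cc(OCOC)c(OCOC)c([Li])c1OCOC | intermediate
26 | 2,3,6-tris(methoxymethoxy)-5-{[(1R,2R,8aS)-1,2,5,5-tetramethyl-1,2,3,5,6,7,8,8a-octahydronaphthalen-1-yl]methyl}benzaldehyde | C[C@@H]1CC=C2[C@@H](CCCC2(C)C)[C@]1(C)Cc1cc(OCOC)c(OCOC)c(C=O)c1OCOC | intermediate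
27 | 2,3,6-trihydroxy-5-{[(1R,2R,8aS)-1,2,5,5-tetramethyl-1,2,3,5,6,7,8,8a-octahydronaphthalen-1-yl]methyl}benzaldehyde | C[C@@H]1CC=C2[C@@H](CCCC2(C)C)[C@]1(C)Cc1cc(O)c(O)c(C=O)c1O | intermediate
28 | 5-hydroxy-2-oxo-6-{[(1R,2R,8aS)-1,2,5,5-tetramethyl-1,2,3,5,6,7,8,8a-octahydronaphthalen-1-yl]methyl}-1,3-benzodioxole-4-carbaldehyde | C[C@@H]1CC=C2[C@@H](CCCC2(C)C)[C@]1(C)Cc1cc2OC(=O)Oc2c(C=O)c1O | intermediate
29 | pyridinium salt of the aryl sulfate of carbonate 28 | C[C@@H]1CC=C2[C@@H](CCCC2(C)C)[C@]1(C)Cc1cc2OC(=O)Oc2c(C=O)c1OS(=O)(=O)[O-].c1cc[nH+]cc1 | intermediate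
30 | pyridinium 2-formyl-3,4-dihydroxy-6-{[(1R,2R,8aS)-1,2,5,5-tetramethyl-1,2,3,5,6,7,8,8a-octahydronaphthalen-1-yl]methyl}phenyl sulfate | C[C@@H]1CC=C2[C@@H](CCCC2(C)C)[C@]1(C)Cc1cc(O)c(O)c(C=O)c1OS(=O)(=O)[O-].c1cc[nH+]cc1 | intermediate
31 | 2-formyl-3,4-dihydroxy-6-{[(1R,2R,8aS)-1,2,5,5-tetramethyl-1,2,3,5,6,7,8,8a-octahydronaphthalen-1-yl]methyl}phenyl hydrogen sulfate (CNP0115595.2) | C[C@@H]1CC=C2[C@@H](CCCC2(C)C)[C@]1(C)Cc1cc(O)c(O)c(C=O)c1OS(=O)(=O)O | target

**Totals**
Total step count: 20. Longest linear sequence: 16 steps (from 1 through steps 1, 2, 4, 5, 6 and 10 to 20).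

**Steps most likely to fail**

Step 12. The boat transition state may be too congested, with the siloxy group pressed against the C4 gem-dimethyl carbon and the benzyl group against C1, so that silyl migration to carbon or decomposition of the ketene acetal outruns the sigmatropic shift. The fallback sets out from benzyl lactone 16 and uses the oxygen-free relative of the same shift. Reduction with i-Bu2AlH (CH2Cl2, −78 °C) should give the lactol (2RS,3S,4R,6R)-6-(6,6-dimethylcyclohex-1-en-1-yl)-4-methyl-3-[2,4,5-tris(methoxymethoxy)benzyl]oxan-2-ol F1. Mesylation and elimination (MsCl, Et3N, then warming) should give the enol ether (2R,4R)-2-(6,6-dimethylcyclohex-1-en-1-yl)-4-methyl-5-[2,4,5-tris(methoxymethoxy)benzyl]-3,4-dihydro-2H-pyran F2. Thermolysis of F2 (base-washed sealed tube, 200–230 °C) is a Claisen rearrangement of an allyl vinyl ether through the same bridged boat, now without a siloxy group on the central carbon, and delivers the C9 aldehyde directly, so the route is rejoined at aldehyde 22.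

Step 19. Sulfation of the hindered, hydrogen-bonded phenol between the benzylic carbon and the aldehyde may be slow, and premature opening of the carbonate would expose the catechol oxygens and erode site selectivity. The fallback sets out from carbonate 28 and uses a protected, more electrophilic sulfuryl donor. Deprotonation with NaN(SiMe3)2 (THF, −78 °C) and reaction with isobutyl chlorosulfate should give the neutral, chromatographable diester 4-formyl-2-oxo-6-{[(1R,2R,8aS)-1,2,5,5-tetramethyl-1,2,3,5,6,7,8,8a-octahydronaphthalen-1-yl]methyl}-1,3-benzodioxol-5-yl isobutyl sulfate F3. Dealkylation with NaI in acetone (55 °C) should give the sodium aryl sulfate of the carbonate F4. Stirring F4 in aqueous pyridine and passing it through the acid resin returns the route at target 31.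

Step 10. The electron-rich benzyl bromide may ionise and self-condense faster than it is captured, and proton transfer between product and enolate may lead to double alkylation. The fallback sets out from lactone 10 and the stable aldehyde 12. Aldol addition of enolate 15 to 12 (THF, −78 °C) should give the β-hydroxy lactone (4R,6R)-6-(6,6-dimethylcyclohex-1-en-1-yl)-3-{hydroxy[2,4,5-tris(methoxymethoxy)phenyl]methyl}-4-methyloxan-2-one F5. Mesylation and elimination with DBU should give the benzylidene lactone (3E,4R,6R)-6-(6,6-dimethylcyclohex-1-en-1-yl)-4-methyl-3-[2,4,5-tris(methoxymethoxy)benzylidene]oxan-2-one F6. Conjugate reduction with Stryker's reagent [(Ph3P)CuH]6, which leaves the isolated ring A alkene alone, rejoins the route at benzyl lactone 16; the C3 configuration is immaterial.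

**Further compounds**
F1 | step 12 | (2RS,3S,4R,6R)-6-(6,6-dimethylcyclohex-1-en-1-yl)-4-methyl-3-[2,4,5-tris(methoxymethoxy)benzyl]oxan-2-ol | OC1[C@@H](Cc2cc(OCOC)c(OCOC)cc2OCOC)[C@H](C)C[C@H](C3=CCCCC3(C)C)O1
F2 | step 12 | (2R,4R)-2-(6,6-dimethylcyclohex-1-en-1-yl)-4-methyl-5-[2,4,5-tris(methoxymethoxy)benzyl]-3,4-dihydro-2H-pyran | C1=C(Cc2cc(OCOC)c(OCOC)cc2OCOC)[C@H](C)C[C@H](C3=CCCCC3(C)C)O1
F3 | step 19 | 4-formyl-2-oxo-6-{[(1R,2R,8aS)-1,2,5,5-tetramethyl-1,2,3,5,6,7,8,8a-octahydronaphthalen-1-yl]methyl}-1,3-benzodioxol-5-yl isobutyl sulfate | C[C@@H]1CC=C2[C@@H](CCCC2(C)C)[C@]1(C)Cc1cc2OC(=O)Oc2c(C=O)c1OS(=O)(=O)OCC(C)C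
F4 | step 19 | sodium 4-formyl-2-oxo-6-{[(1R,2R,8aS)-1,2,5,5-tetramethyl-1,2,3,5,6,7,8,8a-octahydronaphthalen-1-yl]methyl}-1,3-benzodioxol-5-yl sulfate | C[C@@H]1CC=C2[C@@H](CCCC2(C)C)[C@]1(C)Cc1cc2OC(=O)Oc2c(C=O)c1OS(=O)(=O)[O-].[Na+]
F5 | step 10 | (4R,6R)-6-(6,6-dimethylcyclohex-1-en-1-yl)-3-{hydroxy[2,4,5-tris(methoxymethoxy)phenyl]methyl}-4-methyloxan-2-one | O=C1C(C(O)c2cc(OCOC)c(OCOC)cc2OCOC)[C@H](C)C[C@H](C3=CCCCC3(C)C)O1
F6 | step 10 | (3E,4R,6R)-6-(6,6-dimethylcyclohex-1-en-1-yl)-4-methyl-3-[2,4,5-tris(methoxymethoxy)benzylidene]oxan-2-one | O=C1/C(=C/c2cc(OCOC)c(OCOC)cc2OCOC)[C@H](C)C[C@H](C3=CCCCC3(C)C)O1
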